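**Retrosynthetic overview**
1. Target ⇐ removal of two TIPS groups; the C5–CH2 bond ⇐ B-alkyl Suzuki coupling of a 5-iodo-7-methoxy-2,3-dihydrobenzofuran with hydroborated allyl ferulate, so the ester arrives intact.
2. 5-Iodide ⇐ sterically controlled C–H borylation/iodination of the 7-methoxy dihydrobenzofuran ⇐ O-methylation of the 7-phenol.
3. Key step: 7-hydroxy-2,3-dihydrobenzofuran ⇐ gold(I)-catalysed furan–yne benzannulation of a furan-tethered alkynyl ether; the benzene ring and the dihydrofuran ring form together and the furan oxygen becomes the 7-OH.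
4. Alkynyl ether ⇐ mono-silylated syn-1,3-diol ⇐ Evans syn-aldol of (R)-4-benzyl-3-(2-furylacetyl)oxazolidinone with TIPS-vanillin; the syn aldol gives the trans-(2R,3S) ring because no bond at either stereocentre is broken afterwards.
5. Ring order: the furan and the two guaiacyl rings are bought; the central benzene ring and the dihydrofuran ring are formed simultaneously in the key step (furan consumed); no ring is made after that.

Assumption: vanillin, 2-(furan-2-yl)acetic acid, (R)-4-benzyl-2-oxazolidinone, (E)-ferulic acid and the reagents named are purchased; the two one-step side branches are steps 1 and 10.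

**Route**

Step 1
Reactants: 1 vanillin (4-hydroxy-3-methoxybenzaldehyde)
Product: 2 3-methoxy-4-[(triisopropylsilyl)oxy]benzaldehyde
Conditions: TIPSCl (1.1 equiv), imidazole (2 equiv), DMF, rt
Reagents that add atoms: chlorotriisopropylsilane (TIPSCl), CC(C)[Si](Cl)(C(C)C)C(C)C
Why: Imidazole-promoted silylation of the phenol (Corey silyl ether formation); TIPS is chosen because it survives KH, n-BuLi, carbonate and the Ir/Pd steps, and no stereocentre is involved.

Step 2
Reactants: 3 2-(furan-2-yl)acetic acid; 4 (4R)-4-benzyl-1,3-oxazolidin-2-one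
Product: 6 (4R)-4-benzyl-3-[2-(furan-2-yl)acetyl]-1,3-oxazolidin-2-one, via mixed anhydride 5 (not isolated)
Conditions: PivCl (1.1 equiv), Et3N (2.5 equiv), THF, −20 °C; then LiCl (1.1 equiv), 4, −20 °C → rt
Reagents that add atoms: none
Why: N-Acylation of the Evans auxiliary through the mixed pivalic anhydride with LiCl/Et3N activation of the oxazolidinone (mixed-anhydride acylation), which avoids a furylacetyl chloride.

Step 3
Reactants: 6 (4R)-4-benzyl-3-[2-(furan-2-yl)acetyl]-1,3-oxazolidin-2-one; 2 3-methoxy-4-[(triisopropylsilyl)oxy]benzaldehyde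
Product: 7 (4R)-4-benzyl-3-[(2S,3R)-2-(furan-2-yl)-3-hydroxy-3-{3-methoxy-4-[(triisopropylsilyl)oxy]phenyl}propanoyl]-1,3-oxazolidin-2-one
Conditions: Bu2BOTf (1.1 equiv), i-Pr2NEt (1.3 equiv), CH2Cl2, −78 → 0 °C; 2, −78 → 0 °C; then pH 7 buffer, MeOH, 30% H2O2, 0 °C
Reagents that add atoms: none
Why: Evans boron syn-aldol reaction: the (Z)-dibutylboron enolate of 6 adds to 2 through a Zimmerman–Traxler chair on the face remote from the benzyl group of the (R)-auxiliary, which sets both new stereocentres (2S,3R, syn) that later become C3 (S) and C2 (R) of the dihydrobenzofuran.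

Step 4
Reactants: 7 (the syn-aldol imide)
Product: 8 (1R,2S)-2-(furan-2-yl)-1-{3-methoxy-4-[(triisopropylsilyl)oxy]phenyl}propane-1,3-diol
Conditions: LiBH4 (2 equiv), MeOH (2 equiv), THF, 0 °C
Reagents that add atoms: none
Why: Reductive removal of the Evans auxiliary with LiBH4 (hydride attack on the exocyclic imide carbonyl) gives the primary alcohol without touching either stereocentre and returns 4.

Step 5
Reactants: 8 (the 1,3-diol)
Product: 9 (1R,2S)-2-(furan-2-yl)-1-{3-methoxy-4-[(triisopropylsilyl)oxy]phenyl}-3-[(triisopropylsilyl)oxy]propan-1-ol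
Conditions: TIPSCl (1.05 equiv), imidazole, DMF, 0 °C → rt
Reagents that add atoms: chlorotriisopropylsilane (TIPSCl), CC(C)[Si](Cl)(C(C)C)C(C)C
Why: Sterically controlled silylation of the primary hydroxyl in preference to the hindered secondary benzylic one; TIPS rather than TBS is used so that the group does not migrate to the secondary alkoxide in step 6.

Step 6
Reactants: 9 (the secondary alcohol)
Product: 11 (1R,2S)-1-(ethynyloxy)-2-(furan-2-yl)-1-{3-methoxy-4-[(triisopropylsilyl)oxy]phenyl}-3-[(triisopropylsilyl)oxy]propane, via dichlorovinyl ether 10 (not isolated)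
Conditions: KH (2 equiv), THF, 0 °C; Cl2C=CHCl (1.1 equiv), −50 °C → rt; then n-BuLi (2.5 equiv), −78 → −40 °C; MeOH, −78 °C; quick filtration through Et3N-deactivated silica, used at once
Reagents that add atoms: trichloroethylene, ClC=C(Cl)Cl
Why: Greene alkynyl ether synthesis: the potassium alkoxide adds to dichloroacetylene generated in situ from trichloroethylene to give the (E)-1,2-dichlorovinyl ether, and n-BuLi then effects HCl elimination and Cl–Li exchange to the lithium alkoxyacetylide, which MeOH protonates; the carbinol C–O bond is never broken, so the configuration is retained.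

Step 7 (key step)
Reactants: 11 (the furan-tethered alkynyl ether)
Product: 13 (2R,3S)-2-{3-methoxy-4-[(triisopropylsilyl)oxy]phenyl}-3-{[(triisopropylsilyl)oxy]methyl}-2,3-dihydro-1-benzofuran-7-ol, via arene oxide 12 (not isolated)
Conditions: [Mes3PAu]NTf2 (2 mol %), 4 Å MS, CH2Cl2, −20 °C → rt
Reagents that add atoms: none
Why: Hashmi gold(I) furan–yne phenol synthesis in its alkynyl-ether variant: the Au-activated ynol ether is attacked at its O-bearing carbon by the furan C2=C3 bond, the cyclopropyl gold carbene opens the furan to a dienal carbene that closes to the oxepine/arene oxide, and the ring oxygen directs epoxide opening so that the former furan oxygen ends as the 7-OH; the benzene ring and the dihydrofuran ring therefore form in one operation and, since no bond to C2 or C3 is broken, the syn-aldol diad becomes the trans-(2R,3S) dihydrobenzofuran.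

Step 8
Reactants: 13 (the 7-phenol)
Product: 14 (2R,3S)-7-methoxy-2-{3-methoxy-4-[(triisopropylsilyl)oxy]phenyl}-3-{[(triisopropylsilyl)oxy]methyl}-2,3-dihydro-1-benzofuran
Conditions: MeI (3 equiv), K2CO3 (2 equiv), acetone, rt
Reagents that add atoms: iodomethane, CI
Why: Williamson O-methylation of the only free phenol under mild carbonate conditions that leave the silyl ethers and both stereocentres untouched.

Step 9
Reactants: 14 (the 7-methoxy dihydrobenzofuran)
Product: 16 (2R,3S)-5-iodo-7-methoxy-2-{3-methoxy-4-[(triisopropylsilyl)oxy]phenyl}-3-{[(triisopropylsilyl)oxy]methyl}-2,3-dihydro-1-benzofuran, via aryl boronate 15 (not isolated)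
Conditions: [Ir(cod)OMe]2 (1.5 mol %), dtbpy (3 mol %), B2pin2 (1.0 equiv), THF, 80 °C; evaporate; CuI (10 mol %), 1,10-phenanthroline (20 mol %), KI (1.5 equiv), MeOH/H2O, air, 80 °C
Reagents that add atoms: bis(pinacolato)diboron, CC1(C)OB(OC1(C)C)B1OC(C)(C)C(C)(C)O1 (its boron unit remains only in 15); potassium iodide, [K+].[I-]
Why: Sterically governed Ir-catalysed C–H borylation (Hartwig–Miyaura) occurs at C5, the only aromatic C–H with no ortho substituent on either side, and the crude boronate undergoes Cu-catalysed aerobic ipso-iododeboronation in the same flask, giving the 5-iodide regiospecifically.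

Step 10
Reactants: 17 (E)-ferulic acid
Product: 18 prop-2-en-1-yl (2E)-3-(4-hydroxy-3-methoxyphenyl)prop-2-enoate (allyl ferulate)
Conditions: KHCO3 (1.1 equiv), allyl bromide (1.1 equiv), DMF, rt → 40 °C
Reagents that add atoms: allyl bromide, C=CCBr
Why: SN2 O-alkylation of the carboxylate only, since bicarbonate deprotonates the acid (pKa about 4.5) but not the phenol (pKa about 10); the E alkene is untouched.

Step 11
Reactants: 16 (the 5-iodide); 18 allyl ferulate
Product: 20 3-[(2R,3S)-7-methoxy-2-{3-methoxy-4-[(triisopropylsilyl)oxy]phenyl}-3-{[(triisopropylsilyl)oxy]methyl}-2,3-dihydro-1-benzofuran-5-yl]propyl (2E)-3-(4-hydroxy-3-methoxyphenyl)prop-2-enoate, via alkylborane 19 (not isolated)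
Conditions: 18 (1.5 equiv), 9-BBN (2.1 equiv per 18), THF, 0 °C → rt; then 16, Pd(dppf)Cl2·CH2Cl2 (5 mol %), aq K3PO4 (3 M), DMF, rt → 50 °C
Reagents that add atoms: 9-borabicyclo[3.3.1]nonane, [H]B1C2CCCC1CCC2 (its boron units remain only in 19)
Why: Anti-Markovnikov hydroboration of the terminal allyl alkene with 9-BBN (the conjugated cinnamate C=C and the ester are inert at rt, and the phenol is merely converted into its borinate) followed by B-alkyl Suzuki–Miyaura coupling with the aryl iodide builds the C5–CH2 bond and brings in the intact ferulate ester.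

Step 12
Reactants: 20 (the bis-TIPS ether)
Product: 21 3-[(2R,3S)-2-(4-hydroxy-3-methoxyphenyl)-3-(hydroxymethyl)-7-methoxy-2,3-dihydro-1-benzofuran-5-yl]propyl (2E)-3-(4-hydroxy-3-methoxyphenyl)prop-2-enoate (target, CNP0149450.1)
Conditions: TBAF (3 equiv), AcOH (3 equiv), THF, 0 °C → rt
Reagents that add atoms: none
Why: Fluoride-mediated cleavage of the aryl and the primary alkyl TIPS ethers, buffered with AcOH so that the cinnamate ester is not attacked and the 4-hydroxyphenyl-substituted benzylic ether cannot open through a quinone methide; the stereocentres are unchanged.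

**Compound list**
1 | vanillin (4-hydroxy-3-methoxybenzaldehyde) | COc1cc(C=O)ccc1O | starting material
2 | 3-methoxy-4-[(triisopropylsilyl)oxy]benzaldehyde | COc1cc(C=O)ccc1O[Si](C(C)C)(C(C)C)C(C)C | intermediate
3 | 2-(furan-2-yl)acetic acid | OC(=O)Cc1ccco1 | starting material
4 | (4R)-4-benzyl-1,3-oxazolidin-2-one | O=C1N[C@H](Cc2ccccc2)CO1 | starting material
5 | 2-(furan-2-yl)acetic pivalic anhydride | CC(C)(C)C(=O)OC(=O)Cc1ccco1 | intermediate (not isolated)
6 | (4R)-4-benzyl-3-[2-(furan-2-yl)acetyl]-1,3-oxazolidin-2-one | O=C(Cc1ccco1)N1C(=O)OC[C@H]1Cc1ccccc1 | intermediate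
7 | (4R)-4-benzyl-3-[(2S,3R)-2-(furan-2-yl)-3-hydroxy-3-{3-methoxy-4-[(triisopropylsilyl)oxy]phenyl}propanoyl]-1,3-oxazolidin-2-one | o1cccc1[C@@H](C(=O)N1C(=O)OC[C@H]1Cc1ccccc1)[C@H](c1ccc(O[Si](C(C)C)(C(C)C)C(C)C)c(OC)c1)O | intermediate
8 | (1R,2S)-2-(furan-2-yl)-1-{3-methoxy-4-[(triisopropylsilyl)oxy]phenyl}propane-1,3-diol | o1cccc1[C@@H](CO)[C@H](c1ccc(O[Si](C(C)C)(C(C)C)C(C)C)c(OC)c1)O | intermediate
9 | (1R,2S)-2-(furan-2-yl)-1-{3-methoxy-4-[(triisopropylsilyl)oxy]phenyl}-3-[(triisopropylsilyl)oxy]propan-1-ol | o1cccc1[C@@H](CO[Si](C(C)C)(C(C)C)C(C)C)[C@H](c1ccc(O[Si](C(C)C)(C(C)C)C(C)C)c(OC)c1)O | intermediate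
10 | (E)-1,2-dichlorovinyl ether of 9 at the secondary oxygen, (1R,2S) | o1cccc1[C@@H](CO[Si](C(C)C)(C(C)C)C(C)C)[C@H](c1ccc(O[Si](C(C)C)(C(C)C)C(C)C)c(OC)c1)O/C(Cl)=C\Cl | intermediate (not isolated)
11 | (1R,2S)-1-(ethynyloxy)-2-(furan-2-yl)-1-{3-methoxy-4-[(triisopropylsilyl)oxy]phenyl}-3-[(triisopropylsilyl)oxy]propane | o1cccc1[C@@H](CO[Si](C(C)C)(C(C)C)C(C)C)[C@H](c1ccc(O[Si](C(C)C)(C(C)C)C(C)C)c(OC)c1)OC#C | intermediate
12 | 6,7-epoxy-6,7-dihydro form of 13 (arene oxide, in equilibrium with its oxepine; (2R,3S), configuration at the two epoxide carbons not defined) | C1=CC2OC2C3=C1[C@@H](CO[Si](C(C)C)(C(C)C)C(C)C)[C@H](c1ccc(O[Si](C(C)C)(C(C)C)C(C)C)c(OC)c1)O3 | intermediate (not isolated)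
13 | (2R,3S)-2-{3-methoxy-4-[(triisopropylsilyl)oxy]phenyl}-3-{[(triisopropylsilyl)oxy]methyl}-2,3-dihydro-1-benzofuran-7-ol | c1cc(O)c2c(c1)[C@@H](CO[Si](C(C)C)(C(C)C)C(C)C)[C@H](c1ccc(O[Si](C(C)C)(C(C)C)C(C)C)c(OC)c1)O2 | intermediate
14 | (2R,3S)-7-methoxy-2-{3-methoxy-4-[(triisopropylsilyl)oxy]phenyl}-3-{[(triisopropylsilyl)oxy]methyl}-2,3-dihydro-1-benzofuran | c1cc(OC)c2c(c1)[C@@H](CO[Si](C(C)C)(C(C)C)C(C)C)[C@H](c1ccc(O[Si](C(C)C)(C(C)C)C(C)C)c(OC)c1)O2 | intermediate
15 | 5-(4,4,5,5-tetramethyl-1,3,2-dioxaborolan-2-yl) derivative of 14, (2R,3S) | CC1(C)OB(OC1(C)C)c1cc(OC)c2c(c1)[C@@H](CO[Si](C(C)C)(C(C)C)C(C)C)[C@H](c1ccc(O[Si](C(C)C)(C(C)C)C(C)C)c(OC)c1)O2 | intermediate (not isolated)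
16 | (2R,3S)-5-iodo-7-methoxy-2-{3-methoxy-4-[(triisopropylsilyl)oxy]phenyl}-3-{[(triisopropylsilyl)oxy]methyl}-2,3-dihydro-1-benzofuran | Ic1cc(OC)c2c(c1)[C@@H](CO[Si](C(C)C)(C(C)C)C(C)C)[C@H](c1ccc(O[Si](C(C)C)(C(C)C)C(C)C)c(OC)c1)O2 | intermediate
17 | (E)-ferulic acid | COc1cc(/C=C/C(=O)O)ccc1O | starting material
18 | allyl (E)-ferulate | COc1cc(/C=C/C(=O)OCC=C)ccc1O | intermediate
19 | 3-(9-borabicyclo[3.3.1]nonan-9-yl)propyl (E)-ferulate with the phenol as its O-(9-BBN) borinate | COc1cc(/C=C/C(=O)OCCCB2C3CCCC2CCC3)ccc1OB1C2CCCC1CCC2 | intermediate (not isolated)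
20 | 3-[(2R,3S)-7-methoxy-2-{3-methoxy-4-[(triisopropylsilyl)oxy]phenyl}-3-{[(triisopropylsilyl)oxy]methyl}-2,3-dihydro-1-benzofuran-5-yl]propyl (E)-ferulate | COc1cc(/C=C/C(=O)OCCCc2cc(OC)c3c(c2)[C@@H](CO[Si](C(C)C)(C(C)C)C(C)C)[C@H](c2ccc(O[Si](C(C)C)(C(C)C)C(C)C)c(OC)c2)O3)ccc1O | intermediate
21 | 3-[(2R,3S)-2-(4-hydroxy-3-methoxyphenyl)-3-(hydroxymethyl)-7-methoxy-2,3-dihydro-1-benzofuran-5-yl]propyl (2E)-3-(4-hydroxy-3-methoxyphenyl)prop-2-enoate | COc1cc(/C=C/C(=O)OCCCc2cc(OC)c3c(c2)[C@@H](CO)[C@H](c2ccc(O)c(OC)c2)O3)ccc1O | target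

**Step count**
Total: 12 steps. Longest linear sequence: 10 steps (3 → 21 through steps 2, 3, 4, 5, 6, 7, 8, 9, 11, 12).

**Steps most likely to fail, with fallbacks**

Step 7 (gold benzannulation). The benzylic, electron-rich alkynyl ether may ionise at C2–O, rearrange, be hydrated, or be attacked by the guaiacyl ring instead of the furan. Fallback: set out from 2 and 4 and carry the benzene ring in from the start. Acylate 4 with purchased (2-bromo-3-methoxyphenyl)acetic acid (PivCl, Et3N, LiCl) to the imide (4R)-4-benzyl-3-[2-(2-bromo-3-methoxyphenyl)acetyl]-1,3-oxazolidin-2-one F1. The same Bu2BOTf syn-aldol with 2 gives the (2R,3R) aldol adduct F2, LiBH4 gives the (1R,2S)-2-(2-bromo-3-methoxyphenyl)propane-1,3-diol F3, and TIPSCl/imidazole gives the primary silyl ether F4. A copper-catalysed intramolecular Ullmann C–O coupling of the secondary alcohol onto the aryl bromide (CuI, 3,4,7,8-tetramethyl-1,10-phenanthroline, K3PO4, toluene, 110 °C) then closes the dihydrofuran with retention at the carbinol carbon. This comes back to the route at 14, with the 7-methoxy group already in place.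

Step 6 (Greene alkynyl ether formation). The hindered secondary alkoxide may add poorly to dichloroacetylene or suffer silyl transfer, and the product is labile. Fallback: set out from 9 and avoid any alkoxide stage. Formylate the secondary alcohol (acetic formic anhydride, pyridine, 0 °C) to the formate ester F5. Dibromomethylenation of the formate carbonyl (CBr4, PPh3, CH2Cl2, 0 °C) gives the 2,2-dibromovinyl ether F6. n-BuLi (2.2 equiv, THF, −78 °C) followed by MeOH effects elimination and Br–Li exchange and comes back to the route at 11.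

Step 9 (C–H borylation/iodination). The borylation may be slow on this crowded substrate, and the aerobic Cu/iodide stage may iodinate the silyloxy-arene or strip the aryl TIPS group. Fallback: set out from 14 and use electronic rather than steric control. Bromination with NBS (MeCN, 0 °C), directed para to the ring oxygen, gives the 5-bromo-7-methoxy dihydrobenzofuran F7. F7 takes the place of 16 in step 11 (same 9-BBN/Suzuki conditions, 60 °C) and comes back to the route at 20.

**Further compounds**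
F1 | step 7 | (4R)-4-benzyl-3-[2-(2-bromo-3-methoxyphenyl)acetyl]-1,3-oxazolidin-2-one | COc1cccc(CC(=O)N2C(=O)OC[C@H]2Cc2ccccc2)c1Br
F2 | step 7 | (4R)-4-benzyl-3-[(2R,3R)-2-(2-bromo-3-methoxyphenyl)-3-hydroxy-3-{3-methoxy-4-[(triisopropylsilyl)oxy]phenyl}propanoyl]-1,3-oxazolidin-2-one | COc1cccc(c1Br)[C@@H](C(=O)N1C(=O)OC[C@H]1Cc1ccccc1)[C@H](c1ccc(O[Si](C(C)C)(C(C)C)C(C)C)c(OC)c1)O
F3 | step 7 | (1R,2S)-2-(2-bromo-3-methoxyphenyl)-1-{3-methoxy-4-[(triisopropylsilyl)oxy]phenyl}propane-1,3-diol | COc1cccc(c1Br)[C@@H](CO)[C@H](c1ccc(O[Si](C(C)C)(C(C)C)C(C)C)c(OC)c1)O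
F4 | step 7 | (1R,2S)-2-(2-bromo-3-methoxyphenyl)-1-{3-methoxy-4-[(triisopropylsilyl)oxy]phenyl}-3-[(triisopropylsilyl)oxy]propan-1-ol | COc1cccc(c1Br)[C@@H](CO[Si](C(C)C)(C(C)C)C(C)C)[C@H](c1ccc(O[Si](C(C)C)(C(C)C)C(C)C)c(OC)c1)O
F5 | step 6 | (1R,2S)-2-(furan-2-yl)-1-{3-methoxy-4-[(triisopropylsilyl)oxy]phenyl}-3-[(triisopropylsilyl)oxy]propyl formate | o1cccc1[C@@H](CO[Si](C(C)C)(C(C)C)C(C)C)[C@H](c1ccc(O[Si](C(C)C)(C(C)C)C(C)C)c(OC)c1)OC=O
F6 | step 6 | 2,2-dibromovinyl ether of 9 at the secondary oxygen, (1R,2S) | o1cccc1[C@@H](CO[Si](C(C)C)(C(C)C)C(C)C)[C@H](c1ccc(O[Si](C(C)C)(C(C)C)C(C)C)c(OC)c1)OC=C(Br)Br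
F7 | step 9 | (2R,3S)-5-bromo-7-methoxy-2-{3-methoxy-4-[(triisopropylsilyl)oxy]phenyl}-3-{[(triisopropylsilyl)oxy]methyl}-2,3-dihydro-1-benzofuran | Brc1cc(OC)c2c(c1)[C@@H](CO[Si](C(C)C)(C(C)C)C(C)C)[C@H](c1ccc(O[Si](C(C)C)(C(C)C)C(C)C)c(OC)c1)O2
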